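**Assumption (one line):** compounds 1, 11 and 17 are taken as purchasable; eudesmane numbering is used for the terpene carbons (ring A = C1–C5 and C10, ring B = C5–C10, C14 on C10, C15 on C4, C11 on C7, benzylic carbon = C1′).

## Analysis of the target

The target is a 2,4,6-trihydroxybenzene-1,3-dicarbaldehyde whose last ring carbon is bonded to C1′. C1′ also carries an isobutyl group and C1 of a trans-fused decalin in which rings A and B share the C5–C10 bond. There are six stereocenters, (1′S,1S,4R,5S,7S,10R). H-5 is anti to the C10 methyl group, and the C1 side chain is also anti to that methyl group, so it is axial on ring A. The C4 hydroxyl is axial and syn to C14 (C15 equatorial), and the 2-hydroxypropan-2-yl group at C7 is equatorial and syn to C14. The two tertiary alcohols ionise or dehydrate under protic and Lewis acids, the aryl aldehydes sit between acidic chelated phenols, and the electron-rich arene is open to ipso attack. The hard part is the contiguous C1′–C1–C10 triad with quaternary C10 next to a crowded C1 whose axial substituent cannot be reached by equilibration; the second difficulty is to formylate and deprotect the arene in the presence of the tertiary alcohols. The strategy rests on the fact that C1, which bears C1′, is adjacent to quaternary C10 and that both rings share C5–C10. An (E)-enal C1=C10 carrying C14 as a formyl group and a silyloxydiene C2=C3–C4=C5, joined through C6–C9, therefore contain every ring carbon, and one intramolecular [4+2] cycloaddition closes rings A and B with the C4 oxygen in place. C7 is carried through that step as a malonate carbon, so C1′ is the only stereocenter in the cyclisation substrate.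

## Retrosynthetic reasoning

**36 ⇒ 35 ⇒ 33 ⇒ 32.** The three aryl O–CH3 bonds are cut last. In 35 every methoxy group is ortho to a formyl group, so a soft sulfur nucleophile can remove the methyl groups under basic conditions that the tertiary alcohols tolerate. The two aryl–CHO bonds are cut next, back to dibromide 33 and then to arene 32. Electrophilic formylation with Lewis acids or chloroiminium reagents was set aside because it would ionise the tertiary alcohols; bromination followed by halogen–lithium exchange only costs extra base for the two hydroxyls.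

**32 ⇒ 31 ⇒ 29 ⇒ 28.** The two carbinols are disconnected separately. C11 comes from the equatorial ester 31 and C15 from ketone 28. At C4 the axial trajectory is blocked by the 1,3-diaxial C14 methyl, so a methyl nucleophile must enter equatorially and leave the hydroxyl axial, as the target requires. Ester 31 comes from the geminal diester 29 by loss of one alkoxycarbonyl group and base equilibration to the equatorial epimer. Adding methyl to the ketone first means no ketone is present when base is used, so C5 is never exposed to epimerisation; this matters because the axial C1 substituent makes the position of a C5 equilibrium uncertain.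

**28 ⇒ 27 ⇒ 25 ⇒ 24.** The ketone is the hydrolysis product of silyl enol ether 27. The angular methyl is traced to the formyl group of 24 through sulfonylhydrazone 25. The reduction is placed while C4 is still masked as the enol ether, so the formyl group is the only carbonyl electrophile and no aldehyde/ketone differentiation is needed.

**24 ⇒ 23.** This is the key disconnection: C1–C2 and C5–C10 are cut together. It removes both rings and three stereocenters and leaves an acyclic triene, 23, whose only stereocenter is C1′. The forward reaction must add the diene to one face of the enal and pass through the formyl-endo arrangement.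

**23 ⇒ 22 ⇒ 19 ⇒ 16.** The enal is formed last, by allylic oxidation of 22, because an enal would not survive the silyl triflate and base used to make the dienol ether. The silyloxydiene comes from vinyl ketone 19, which can enolise on one side only. The C6–C7 bond is cut by a Michael disconnection to malonate 16 and divinyl ketone 18, which is generated from 17.

**16 ⇒ 14 ⇒ 10 + 11 + 12.** The allylic alcohol comes from the conjugated ester of 14. C1=C10 is cut as a Wittig bond, because an ester-stabilised ylide gives the required geometry (C1′ cis to C9) and works without base, which protects the α-aryl aldehyde 10. A crossed aldol condensation of two enolisable aldehydes was rejected for poor cross-selectivity and likely loss of configuration at C1′. The C7–C8 bond is cut at the same time: malonate 12 opens cyclopropylphosphonium salt 11, which both joins the tether and releases ylide 13.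

**10 ⇒ 9 ⇒ 8 ⇒ 7 ⇒ 4 ⇒ 1 + 2 (+ 5).** C1′ is set by auxiliary-controlled alkylation of the arylacetyl imide 4. The allylic bromide 5 is used instead of a β-branched alkyl halide for reactivity, and the alkene is hydrogenated afterwards. Reductive removal of the auxiliary and oxidation give 10.

## Alternatives that were turned down

**Alternative 1:** The aromatic ring is built last. Two ring C–C bonds are cut between the acyl carbons of the C1′-substituted malonyl dichloride A2 and the two methylene carbons of ketodiester A3. In the forward step a magnesium enolate of A3 is C-acylated twice by A2 and alkoxide closes and aromatises the ring to the trihydroxyisophthalate A1.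
- For: no electron-rich trimethoxyarene is carried through the synthesis, no O-demethylation is needed, and both future formyl carbons arrive with the ring. On protecting-group economy at the end this plan is stronger than the chosen one.
- Against: A2 has an α-hydrogen and a doubly branched substituent, so ketene formation and steric hindrance work against double acylation. The two chelated ester groups of A1 must still be brought to the aldehyde level next to three free phenols, which in practice means reduction to ortho-hydroxybenzyl alcohols (quinone-methide prone) and re-oxidation. The C1′–C1–C10 triad must be solved separately and without the aryl group.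
- Comparison: it is longer overall and leaves the main stereochemical problem open. The chosen strategy uses the aryl group as the element that steers the cycloaddition.

**Alternative 2:** The C4–C5 bond is cut. A chiral N-heterocyclic carbene turns the aldehyde of the tethered 4-methylcyclohexadienone A5 into an acyl anion equivalent, which adds to one enone arm (intramolecular Stetter reaction) to give enedione A4.
- For: the angular methyl is present from the start, so no formyl-to-methyl reduction is needed; C10 is set by the catalyst; the C4 ketone is delivered directly. On redox economy at C14 and on catalytic control it is stronger than the chosen plan.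
- Against: A5 needs C1′ and C1 already set in an open chain, attached through the secondary, β-branched C1 to the quaternary dienone carbon, a bond that is hard to make by dearomatising alkylation. The C1 stereocenter next to the prochiral carbon would compete with the catalyst. Ring B of A4 still has to lose its enone and gain the three-carbon unit at C7 with stereocontrol, several further steps.
- Comparison: it forms one bond and one ring in the key step, against two bonds and two rings, and the chosen plan has C7 functionality in place from a malonate.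

**Alternative 3:** The C10–C14 and C5–C6 bonds are cut. A methylcuprate adds to C10 of iodo enone A7 anti to the C1 substituent and the resulting C5 enolate displaces the primary iodide to close ring B, giving decalone A6.
- For: the methyl group enters at the right oxidation level, anti addition next to an existing ring substituent is a reliable mode of induction, the C7 side chain is complete and the C4 ketone appears directly. On redox economy and on the C7 centre it is as strong as or stronger than the chosen plan.
- Against: conjugate addition to a β,β-disubstituted enone flanked by tertiary C1 is slow and creates a very crowded quaternary centre. The iodide is β-branched and closes slowly against proton transfer. A7 needs three stereocenters (C1′, C1, C7) set independently, and the C1′/C1 pair, one in the ring and one outside, is the difficult relationship that this plan does not solve.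
- Comparison: in the chosen strategy one stereocenter, C1′, controls C1, C10 and C5 in a single step, and the precursor is acyclic and assembled from three simple pieces.

Key step: step 11

## Route

Step 1
Reactants: 1 2-(2,4,6-trimethoxyphenyl)acetic acid; 2 (4R)-4-benzyl-1,3-oxazolidin-2-one
Product: 4 (4R)-4-benzyl-3-[2-(2,4,6-trimethoxyphenyl)acetyl]-1,3-oxazolidin-2-one, via mixed pivalic anhydride 3 (not isolated)
Conditions: t-BuCOCl, Et3N, THF, −20 °C; then 2, LiCl, −20 °C to rt
Reagents that add atoms: none
Why: Mixed-anhydride N-acylation of an oxazolidinone (LiCl/Et3N activation) is the standard way to attach an arylacetic acid; no stereocenter is formed.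

Step 2
Reactants: 4; 5 3-bromo-2-methylprop-1-ene
Product: 7 (4R)-4-benzyl-3-[(2R)-4-methyl-2-(2,4,6-trimethoxyphenyl)pent-4-enoyl]-1,3-oxazolidin-2-one, via sodium Z-enolate 6 (not isolated)
Conditions: NaN(SiMe3)2, THF, −78 °C; then 5, −78 to −40 °C
Reagents that add atoms: none
Why: Evans-type alkylation: the chelated Z-enolate 6 is attacked on the face opposite the benzyl group, which sets C1′ (2R here, the future 1′S); the reactive allylic bromide is chosen because a β-branched alkyl halide would be too slow for this stabilised enolate.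

Step 3
Reactants: 7
Product: 8 (4R)-4-benzyl-3-[(2R)-4-methyl-2-(2,4,6-trimethoxyphenyl)pentanoyl]-1,3-oxazolidin-2-one
Conditions: H2 (1 atm), 10% Pd/C, EtOAc, rt
Reagents that add atoms: none
Why: Heterogeneous hydrogenation of the 1,1-disubstituted alkene gives the isobutyl group; arene, imide and stereocenter are not affected.

Step 4
Reactants: 8
Product: 9 (2R)-4-methyl-2-(2,4,6-trimethoxyphenyl)pentan-1-ol
Conditions: LiBH4, MeOH (1 equiv), Et2O, 0 °C
Reagents that add atoms: none
Why: Reductive cleavage of the N-acyl oxazolidinone gives the primary alcohol without enolising the α-aryl centre and returns auxiliary 2.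

Step 5
Reactants: 9
Product: 10 (2R)-4-methyl-2-(2,4,6-trimethoxyphenyl)pentanal
Conditions: Dess–Martin periodinane, NaHCO3, CH2Cl2, 0 °C
Reagents that add atoms: none
Why: Buffered Dess–Martin oxidation gives the configurationally labile α-aryl aldehyde without base, and it is used at once; the two ortho methoxy groups twist the ring out of conjugation with the enol and slow enolisation.

Step 6
Reactants: 10; 11 [1-(ethoxycarbonyl)cyclopropyl]triphenylphosphonium tetrafluoroborate; 12 dimethyl propanedioate
Product: 14 dimethyl 2-[(3E,5S)-3-(ethoxycarbonyl)-7-methyl-5-(2,4,6-trimethoxyphenyl)oct-3-en-1-yl]propanedioate, via ester-stabilised ylide 13 (not isolated)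
Conditions: 12, NaH, THF–DMF, 0 °C; 11, rt; then 10, 40 °C
Reagents that add atoms: none
Why: The soft malonate anion opens the activated cyclopropane of 11 at CH2 (homo-conjugate addition), which forms the C7–C8 bond and releases ylide 13 with no free base left when 10 is added; the Wittig reaction of this α-branched, ester-stabilised ylide should give the alkene with the ester trans to C1′ (E), as such ylides normally do.

Step 7
Reactants: 14
Product: 16 dimethyl 2-[(3E,5S)-3-(hydroxymethyl)-7-methyl-5-(2,4,6-trimethoxyphenyl)oct-3-en-1-yl]propanedioate, via sodium malonate enolate 15 (not isolated)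
Conditions: NaH (1.0 equiv), THF, 0 °C; then i-Bu2AlH (2.5 equiv), −78 °C; aq KNaC4H4O6
Reagents that add atoms: none
Why: The malonate is masked in the flask as its sodium enolate 15, which does not accept hydride at −78 °C, so i-Bu2AlH should reduce only the conjugated ethyl ester (1,2-reduction) to the allylic alcohol; alkene geometry and C1′ are unchanged.

Step 8
Reactants: 16; 17 1,5-dichloropentan-3-one
Product: 19 dimethyl 2-[(3E,5S)-3-(hydroxymethyl)-7-methyl-5-(2,4,6-trimethoxyphenyl)oct-3-en-1-yl]-2-(3-oxopent-4-en-1-yl)propanedioate, via divinyl ketone 18 (not isolated)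
Conditions: 17, Et3N, Et2O, 0 °C, filtration; filtrate (excess 18) added to 16, Cs2CO3 (0.3 equiv), MeCN, −10 to 0 °C
Reagents that add atoms: none
Why: Base-catalysed Michael addition of the tertiary malonate C–H to one vinyl group of 18 forms the C6–C7 bond and leaves the second vinyl ketone intact; the excess of 18 suppresses double addition, and C7 becomes quaternary but not stereogenic.

Step 9
Reactants: 19
Product: 22 dimethyl 2-[(3E,5S)-3-(hydroxymethyl)-7-methyl-5-(2,4,6-trimethoxyphenyl)oct-3-en-1-yl]-2-[(2Z)-3-(triisopropylsilyloxy)penta-2,4-dien-1-yl]propanedioate, via trimethylsilyl ether 20 (not isolated), via bis-silyl compound 21 (not isolated)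
Conditions: Me3SiCl, Et3N, CH2Cl2, 0 °C; i-Pr3SiOTf, Et3N, −78 to 0 °C; then K2CO3, MeOH, 0 °C
Reagents that add atoms: triisopropylsilyl trifluoromethanesulfonate, CC(C)[Si](OS(=O)(=O)C(F)(F)F)(C(C)C)C(C)C (chlorotrimethylsilane, C[Si](C)(C)Cl, supplies only the transient silyl group of 20 and 21)
Why: After transient O-silylation, soft enolisation of the ketone (silyl triflate and amine) can occur only toward C5 and gives the cross-conjugated 2-silyloxydiene, expected mainly as the Z enol ether (C6 trans to the vinyl group); brief methanolysis removes only the primary trimethylsilyl ether, because the bulky triisopropylsilyl enol ether is stable to K2CO3 in MeOH.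

Step 10
Reactants: 22
Product: 23 dimethyl 2-[(3E,5S)-3-formyl-7-methyl-5-(2,4,6-trimethoxyphenyl)oct-3-en-1-yl]-2-[(2Z)-3-(triisopropylsilyloxy)penta-2,4-dien-1-yl]propanedioate
Conditions: MnO2, CH2Cl2, rt
Reagents that add atoms: none
Why: MnO2 oxidises the allylic alcohol to the (E)-enal under neutral conditions that spare the silyl dienol ether; the enal is made last so that it never meets silyl triflate or base.

Step 11
Reactants: 23
Product: 24 dimethyl (4aS,5S,8aS)-4a-formyl-5-[(1S)-3-methyl-1-(2,4,6-trimethoxyphenyl)butyl]-8-(triisopropylsilyloxy)-3,4,4a,5,6,8a-hexahydronaphthalene-2,2(1H)-dicarboxylate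
Conditions: PhMe (5 mM), BHT, 2,6-di-tert-butylpyridine (0.1 equiv), 165 °C, sealed tube
Reagents that add atoms: none
Why: This is a thermal intramolecular Diels–Alder reaction of a 1,7,9-decatriene with the formyl group on the tethered dienophile carbon and a 2-silyloxydiene, a known substrate class; the concerted, suprafacial [4+2] addition forms C1–C2 and C5–C10. Ring A closes as the new cyclohexene of the cycloaddition, and ring B closes through the C5–C10 bond with the C6–C9 tether in a chair-like fold (fused mode), helped by the geminal diester at C7. The (E)-enal geometry, with C1′ cis to C9, is copied into the anti relation of the C1 side chain and the C10 formyl group. C5 is set by the formyl-endo, tether-exo transition state, which gives the trans fusion and is also the arrangement that keeps the bulky C1 substituent exo. The absolute sense at C1 and C10 comes from C1′ through allylic 1,3-strain: the C1′–H bond eclipses C1=C10 on the C9 side and the diene adds to the face opposite the 2,4,6-trimethoxyphenyl group. Facial selectivity is therefore the selectivity the step needs, and it is secured by the size difference between the di-ortho-substituted aryl and the isobutyl group. Regiochemistry is fixed by the tether, although it joins the nucleophilic diene terminus C5 to the α-carbon of the enal, so the silyloxy group activates only weakly and heat is needed. Lewis acids are avoided because they would open a stepwise Mukaiyama–Michael path from C5 to C1 and a seven-membered ring.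

Step 12
Reactants: 24
Product: 25 (E)-N-tosylhydrazone of 24 at the C10 formyl group
Conditions: TsNHNH2, THF, 4 Å MS, 50 °C
Reagents that add atoms: 4-methylbenzenesulfonohydrazide, Cc1ccc(cc1)S(=O)(=O)NN
Why: Condensation of the neopentyl aldehyde with the sulfonylhydrazine under neutral dehydrating conditions; the formyl group is the only carbonyl electrophile because C4 is still a silyl enol ether.

Step 13
Reactants: 25
Product: 27 dimethyl (4aR,5S,8aS)-4a-methyl-5-[(1S)-3-methyl-1-(2,4,6-trimethoxyphenyl)butyl]-8-(triisopropylsilyloxy)-3,4,4a,5,6,8a-hexahydronaphthalene-2,2(1H)-dicarboxylate, via N-boryl hydrazide 26 (not isolated)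
Conditions: catecholborane, CHCl3, 0 °C to rt; then NaOAc·3H2O, 60 °C
Reagents that add atoms: none
Why: Hydride transfer from catecholborane to the C=N bond and acetate-induced loss of sulfinate and N2 from 26 (the mild variant of the Caglioti reduction) turn C14 into the angular methyl without acid, so the silyl enol ether should survive; C10 keeps its configuration.

Step 14
Reactants: 27
Product: 28 dimethyl (4aR,5S,8aS)-4a-methyl-5-[(1S)-3-methyl-1-(2,4,6-trimethoxyphenyl)butyl]-8-oxo-octahydronaphthalene-2,2(1H)-dicarboxylate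
Conditions: Bu4NF, AcOH, THF, 0 °C
Reagents that add atoms: none
Why: Fluoride cleaves the Si–O bond and the enolate is protonated at C3 by the acetic acid buffer, which gives the C4 ketone without conditions that would enolise toward C5; the trans fusion from step 11 is kept.

Step 15
Reactants: 28
Product: 29 dimethyl (4aR,5S,8R,8aS)-8-hydroxy-4a,8-dimethyl-5-[(1S)-3-methyl-1-(2,4,6-trimethoxyphenyl)butyl]octahydronaphthalene-2,2(1H)-dicarboxylate
Conditions: MeMgBr, CeCl3, THF, −78 °C
Reagents that add atoms: methylmagnesium bromide, C[Mg]Br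
Why: The organocerium reagent should add to the hindered, enolisable ketone faster than to the neopentyl-type malonate esters at −78 °C; axial approach is blocked by the 1,3-diaxial C10 methyl, so methyl enters equatorially and the C4 hydroxyl ends axial, syn to C14 (4R in eudesmane numbering).

Step 16
Reactants: 29
Product: 31 methyl (2S,4aR,5S,8R,8aS)-8-hydroxy-4a,8-dimethyl-5-[(1S)-3-methyl-1-(2,4,6-trimethoxyphenyl)butyl]decahydronaphthalene-2-carboxylate, via C7-epimeric ester mixture 30 (not isolated)
Conditions: LiCl, H2O, DMSO, 150 °C; then NaOMe, MeOH, 50 °C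
Reagents that add atoms: none
Why: Krapcho dealkoxycarbonylation (chloride attacks one ester methyl, CO2 is lost, the enolate is protonated) gives the monoester as the epimer mixture 30; methoxide then equilibrates C7 through the ester enolate toward the equatorial epimer (7S), and the minor axial epimer can be resubmitted. No ketone is present, so C5 is not touched.

Step 17
Reactants: 31
Product: 32 (1R,4S,4aR,7S,8aS)-7-(2-hydroxypropan-2-yl)-1,4a-dimethyl-4-[(1S)-3-methyl-1-(2,4,6-trimethoxyphenyl)butyl]decahydronaphthalen-1-ol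
Conditions: MeMgBr (excess), THF, 0 °C to rt
Reagents that add atoms: methylmagnesium bromide, C[Mg]Br
Why: Double Grignard addition to the methyl ester gives the C11 tertiary alcohol; the C4 alkoxide is a spectator and C7 keeps its configuration because addition outruns ester enolisation.

Step 18
Reactants: 32
Product: 33 (1R,4S,4aR,7S,8aS)-4-[(1S)-1-(3,5-dibromo-2,4,6-trimethoxyphenyl)-3-methylbutyl]-7-(2-hydroxypropan-2-yl)-1,4a-dimethyldecahydronaphthalen-1-ol
Conditions: NBS (2.05 equiv), MeCN, 0 °C, dark
Reagents that add atoms: N-bromosuccinimide, BrN1C(=O)CCC1=O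
Why: Electrophilic aromatic bromination: the two free ring positions, each between two methoxy groups, are the most nucleophilic sites and should react at 0 °C without acid, so the tertiary alcohols are safe.

Step 19
Reactants: 33
Product: 35 5-{(1S)-1-[(1S,4R,4aS,6S,8aR)-4-hydroxy-6-(2-hydroxypropan-2-yl)-4,8a-dimethyldecahydronaphthalen-1-yl]-3-methylbutyl}-2,4,6-trimethoxybenzene-1,3-dicarbaldehyde, via tetralithiated arene 34 (not isolated)
Conditions: MeLi (2 equiv), then t-BuLi (4.4 equiv), THF, −78 °C; then DMF, −78 to 0 °C; aq NH4Cl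
Reagents that add atoms: N,N-dimethylformamide, CN(C)C=O
Why: After deprotonation of the two hydroxyls, double bromine–lithium exchange gives 34, each aryl carbanion being stabilised by two flanking methoxy groups; formylation with the formamide and hydrolysis give the dialdehyde. This replaces Lewis-acid formylation, which the tertiary alcohols would not survive.

Step 20
Reactants: 35
Product: 36 2,4,6-trihydroxy-5-{(1S)-1-[(1S,4R,4aS,6S,8aR)-4-hydroxy-6-(2-hydroxypropan-2-yl)-4,8a-dimethyldecahydronaphthalen-1-yl]-3-methylbutyl}benzene-1,3-dicarbaldehyde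
Conditions: NaSEt, DMF, 120 °C; then aq HCl
Reagents that add atoms: none
Why: Thiolate SN2 attack at the methyl groups cleaves the three aryl methyl ethers, each activated by an ortho formyl group, under basic conditions that leave the tertiary alcohols intact; acidification gives the hydrogen-bonded triphenol.

## Compound list

1 | 2-(2,4,6-trimethoxyphenyl)acetic acid | COc1cc(OC)c(CC(=O)O)c(OC)c1 | starting material
2 | (4R)-4-benzyl-1,3-oxazolidin-2-one | O=C1N[C@H](Cc2ccccc2)CO1 | starting material
3 | 2,2-dimethylpropanoic 2-(2,4,6-trimethoxyphenyl)acetic anhydride | CC(C)(C)C(=O)OC(=O)Cc1c(OC)cc(OC)cc1OC | intermediate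
4 | (4R)-4-benzyl-3-[2-(2,4,6-trimethoxyphenyl)acetyl]-1,3-oxazolidin-2-one | COc1cc(OC)c(CC(=O)N2[C@H](Cc3ccccc3)COC2=O)c(OC)c1 | intermediate
5 | 3-bromo-2-methylprop-1-ene | C=C(C)CBr | starting material
6 | sodium (Z)-enolate of 4 | [Na+].COc1cc(OC)c(/C=C(\[O-])N2[C@H](Cc3ccccc3)COC2=O)c(OC)c1 | intermediate
7 | (4R)-4-benzyl-3-[(2R)-4-methyl-2-(2,4,6-trimethoxyphenyl)pent-4-enoyl]-1,3-oxazolidin-2-one | C=C(C)C[C@H](c1c(OC)cc(OC)cc1OC)C(=O)N1[C@H](Cc2ccccc2)COC1=O | intermediate
8 | (4R)-4-benzyl-3-[(2R)-4-methyl-2-(2,4,6-trimethoxyphenyl)pentanoyl]-1,3-oxazolidin-2-one | CC(C)C[C@H](c1c(OC)cc(OC)cc1OC)C(=O)N1[C@H](Cc2ccccc2)COC1=O | intermediate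
9 | (2R)-4-methyl-2-(2,4,6-trimethoxyphenyl)pentan-1-ol | CC(C)C[C@H](c1c(OC)cc(OC)cc1OC)CO | intermediate
10 | (2R)-4-methyl-2-(2,4,6-trimethoxyphenyl)pentanal | CC(C)C[C@H](c1c(OC)cc(OC)cc1OC)C=O | intermediate
11 | [1-(ethoxycarbonyl)cyclopropyl]triphenylphosphonium tetrafluoroborate | CCOC(=O)C1(CC1)[P+](c1ccccc1)(c1ccccc1)c1ccccc1.F[B-](F)(F)F | starting material
12 | dimethyl propanedioate | COC(=O)CC(=O)OC | starting material
13 | ethyl 5,5-bis(methoxycarbonyl)-2-(triphenylphosphoranylidene)pentanoate | CCOC(=O)C(CCC(C(=O)OC)C(=O)OC)=P(c1ccccc1)(c1ccccc1)c1ccccc1 | intermediate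
14 | dimethyl 2-[(3E,5S)-3-(ethoxycarbonyl)-7-methyl-5-(2,4,6-trimethoxyphenyl)oct-3-en-1-yl]propanedioate | CC(C)C[C@H](c1c(OC)cc(OC)cc1OC)/C=C(C(=O)OCC)\CCC(C(=O)OC)C(=O)OC | intermediate
15 | sodium malonate enolate of 14 | [Na+].CC(C)C[C@H](c1c(OC)cc(OC)cc1OC)/C=C(C(=O)OCC)\CC[C-](C(=O)OC)C(=O)OC | intermediate
16 | dimethyl 2-[(3E,5S)-3-(hydroxymethyl)-7-methyl-5-(2,4,6-trimethoxyphenyl)oct-3-en-1-yl]propanedioate | CC(C)C[C@H](c1c(OC)cc(OC)cc1OC)/C=C(CO)\CCC(C(=O)OC)C(=O)OC | intermediate
17 | 1,5-dichloropentan-3-one | ClCCC(=O)CCCl | starting material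
18 | penta-1,4-dien-3-one (divinyl ketone) | C=CC(=O)C=C | intermediate
19 | dimethyl 2-[(3E,5S)-3-(hydroxymethyl)-7-methyl-5-(2,4,6-trimethoxyphenyl)oct-3-en-1-yl]-2-(3-oxopent-4-en-1-yl)propanedioate | CC(C)C[C@H](c1c(OC)cc(OC)cc1OC)/C=C(CO)\CCC(CCC(=O)C=C)(C(=O)OC)C(=O)OC | intermediate
20 | O-trimethylsilyl ether of 19 | CC(C)C[C@H](c1c(OC)cc(OC)cc1OC)/C=C(CO[Si](C)(C)C)\CCC(CCC(=O)C=C)(C(=O)OC)C(=O)OC | intermediate
21 | O-trimethylsilyl ether of 22 | CC(C)C[C@H](c1c(OC)cc(OC)cc1OC)/C=C(CO[Si](C)(C)C)\CCC(C/C=C(O[Si](C(C)C)(C(C)C)C(C)C)/C=C)(C(=O)OC)C(=O)OC | intermediate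
22 | dimethyl 2-[(3E,5S)-3-(hydroxymethyl)-7-methyl-5-(2,4,6-trimethoxyphenyl)oct-3-en-1-yl]-2-[(2Z)-3-(triisopropylsilyloxy)penta-2,4-dien-1-yl]propanedioate | CC(C)C[C@H](c1c(OC)cc(OC)cc1OC)/C=C(CO)\CCC(C/C=C(O[Si](C(C)C)(C(C)C)C(C)C)/C=C)(C(=O)OC)C(=O)OC | intermediate
23 | dimethyl 2-[(3E,5S)-3-formyl-7-methyl-5-(2,4,6-trimethoxyphenyl)oct-3-en-1-yl]-2-[(2Z)-3-(triisopropylsilyloxy)penta-2,4-dien-1-yl]propanedioate | CC(C)C[C@H](c1c(OC)cc(OC)cc1OC)/C=C(C=O)\CCC(C/C=C(O[Si](C(C)C)(C(C)C)C(C)C)/C=C)(C(=O)OC)C(=O)OC | intermediate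
24 | dimethyl (4aS,5S,8aS)-4a-formyl-5-[(1S)-3-methyl-1-(2,4,6-trimethoxyphenyl)butyl]-8-(triisopropylsilyloxy)-3,4,4a,5,6,8a-hexahydronaphthalene-2,2(1H)-dicarboxylate | CC(C)C[C@H](c3c(OC)cc(OC)cc3OC)[C@@H]1CC=C(O[Si](C(C)C)(C(C)C)C(C)C)[C@H]2CC(C(=O)OC)(C(=O)OC)CC[C@]12C=O | intermediate
25 | (E)-N-tosylhydrazone of 24 | CC(C)C[C@H](c3c(OC)cc(OC)cc3OC)[C@@H]1CC=C(O[Si](C(C)C)(C(C)C)C(C)C)[C@H]2CC(C(=O)OC)(C(=O)OC)CC[C@]12/C=N/NS(=O)(=O)c4ccc(C)cc4 | intermediate
26 | N-(1,3,2-benzodioxaborol-2-yl)-N′-tosylhydrazine formed from 25 | CC(C)C[C@H](c3c(OC)cc(OC)cc3OC)[C@@H]1CC=C(O[Si](C(C)C)(C(C)C)C(C)C)[C@H]2CC(C(=O)OC)(C(=O)OC)CC[C@]12CN(B4Oc5ccccc5O4)NS(=O)(=O)c6ccc(C)cc6 | intermediate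
27 | dimethyl (4aR,5S,8aS)-4a-methyl-5-[(1S)-3-methyl-1-(2,4,6-trimethoxyphenyl)butyl]-8-(triisopropylsilyloxy)-3,4,4a,5,6,8a-hexahydronaphthalene-2,2(1H)-dicarboxylate | CC(C)C[C@H](c3c(OC)cc(OC)cc3OC)[C@@H]1CC=C(O[Si](C(C)C)(C(C)C)C(C)C)[C@H]2CC(C(=O)OC)(C(=O)OC)CC[C@]12C | intermediate
28 | dimethyl (4aR,5S,8aS)-4a-methyl-5-[(1S)-3-methyl-1-(2,4,6-trimethoxyphenyl)butyl]-8-oxo-octahydronaphthalene-2,2(1H)-dicarboxylate | CC(C)C[C@H](c3c(OC)cc(OC)cc3OC)[C@@H]1CCC(=O)[C@H]2CC(C(=O)OC)(C(=O)OC)CC[C@]12C | intermediate
29 | dimethyl (4aR,5S,8R,8aS)-8-hydroxy-4a,8-dimethyl-5-[(1S)-3-methyl-1-(2,4,6-trimethoxyphenyl)butyl]octahydronaphthalene-2,2(1H)-dicarboxylate | CC(C)C[C@H](c3c(OC)cc(OC)cc3OC)[C@@H]1CC[C@@](C)(O)[C@H]2CC(C(=O)OC)(C(=O)OC)CC[C@]12C | intermediate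
30 | methyl (4aR,5S,8R,8aS)-8-hydroxy-4a,8-dimethyl-5-[(1S)-3-methyl-1-(2,4,6-trimethoxyphenyl)butyl]decahydronaphthalene-2-carboxylate, both C2 epimers | CC(C)C[C@H](c3c(OC)cc(OC)cc3OC)[C@@H]1CC[C@@](C)(O)[C@H]2CC(C(=O)OC)CC[C@]12C | intermediate
31 | methyl (2S,4aR,5S,8R,8aS)-8-hydroxy-4a,8-dimethyl-5-[(1S)-3-methyl-1-(2,4,6-trimethoxyphenyl)butyl]decahydronaphthalene-2-carboxylate | CC(C)C[C@H](c3c(OC)cc(OC)cc3OC)[C@@H]1CC[C@@](C)(O)[C@H]2C[C@@H](C(=O)OC)CC[C@]12C | intermediate
32 | (1R,4S,4aR,7S,8aS)-7-(2-hydroxypropan-2-yl)-1,4a-dimethyl-4-[(1S)-3-methyl-1-(2,4,6-trimethoxyphenyl)butyl]decahydronaphthalen-1-ol | CC(C)C[C@H](c3c(OC)cc(OC)cc3OC)[C@@H]1CC[C@@](C)(O)[C@H]2C[C@@H](C(C)(C)O)CC[C@]12C | intermediate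
33 | (1R,4S,4aR,7S,8aS)-4-[(1S)-1-(3,5-dibromo-2,4,6-trimethoxyphenyl)-3-methylbutyl]-7-(2-hydroxypropan-2-yl)-1,4a-dimethyldecahydronaphthalen-1-ol | CC(C)C[C@H](c3c(OC)c(Br)c(OC)c(Br)c3OC)[C@@H]1CC[C@@](C)(O)[C@H]2C[C@@H](C(C)(C)O)CC[C@]12C | intermediate
34 | 3,5-dilithio arene dilithium dialkoxide derived from 33 | CC(C)C[C@H](c3c(OC)c([Li])c(OC)c([Li])c3OC)[C@@H]1CC[C@@](C)(O[Li])[C@H]2C[C@@H](C(C)(C)O[Li])CC[C@]12C | intermediate
35 | 5-{(1S)-1-[(1S,4R,4aS,6S,8aR)-4-hydroxy-6-(2-hydroxypropan-2-yl)-4,8a-dimethyldecahydronaphthalen-1-yl]-3-methylbutyl}-2,4,6-trimethoxybenzene-1,3-dicarbaldehyde | CC(C)C[C@H](c3c(OC)c(C=O)c(OC)c(C=O)c3OC)[C@@H]1CC[C@@](C)(O)[C@H]2C[C@@H](C(C)(C)O)CC[C@]12C | intermediate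
36 | 2,4,6-trihydroxy-5-{(1S)-1-[(1S,4R,4aS,6S,8aR)-4-hydroxy-6-(2-hydroxypropan-2-yl)-4,8a-dimethyldecahydronaphthalen-1-yl]-3-methylbutyl}benzene-1,3-dicarbaldehyde | CC(C)C[C@H](c1c(O)c(C=O)c(O)c(C=O)c1O)[C@@H]1CC[C@@](C)(O)[C@H]2C[C@@H](C(C)(C)O)CC[C@]12C | target

## Step count and least certain steps

Total step count: 20. Longest linear sequence: 20 steps (1 to 36); compounds 2, 5, 11, 12 and 17 enter as purchased materials.

**Step 11 (key step).** The cycloaddition may be slow, because the tether joins the nucleophilic diene terminus C5 to the α-carbon of a hindered trisubstituted enal. Three processes could then compete: thermal decomposition, a hetero-cycloaddition in which the enal acts as heterodiene toward the enol ether (C5 to C1, seven-membered ring), and addition to the wrong face of the enal if the allylic-strain bias is weaker than expected. A cis-fused minor adduct would differ only at C5; because the C1 side chain is axial in the trans series, the route does not count on a base equilibration at ketone 28 to correct it.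
Fallback (from 19, back at 28): the enol ether is replaced by an alkenylboronate, which keeps the C4 oxygen latent but cannot act as a Michael donor, so Me2AlCl activation of the enal becomes possible. The hydroxyl of 19 is silylated with Me3SiCl, the ketone is converted with KN(SiMe3)2 and PhNTf2 into its enol triflate, and the silyl ether is removed to give dienyl triflate F1. Miyaura borylation (B2pin2, PdCl2(PPh3)2, PPh3, KOPh) gives dienylboronate F2, and MnO2 gives boryl trienal F3. Cycloaddition on heating or with Me2AlCl at low temperature gives alkenylboronate cycloadduct F4. Condensation with TsNHNH2 gives tosylhydrazone F5, and catecholborane reduction gives the angular methyl compound F6. NaBO3·4H2O oxidises the C–B bond and the enol tautomerises to ketone 28.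

**Step 6.** Ring opening of 11 by the malonate may be incomplete, or the Wittig reaction of the hindered aldehyde may be slow enough for residual base to erode the configuration of 10 at C1′.
Fallback (from 10, back at 14): Wittig reaction of 10 with the shelf-stable 3-(triphenylphosphoranylidene)oxolan-2-one gives alkylidene lactone F7; HBr in ethanol opens the lactone to bromo ester F8; alkylation of the sodium salt of 12 with F8 gives 14.

**Step 7.** If the enolate masking is incomplete, hydride may attack the malonate esters; some conjugate reduction of the enoate is also possible.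
Fallback (from 14, back at 16): LiOH hydrolyses the two unhindered malonate methyl esters in preference to the hindered conjugated ethyl ester to give malonic acid F9. As its dilithium carboxylate it does not accept hydride, and i-Bu2AlH reduces the enoate to hydroxy diacid F10. Me3SiCHN2 in MeOH re-esterifies it to 16.

**Step 8.** Divinyl ketone may oligomerise under base, or a second malonate may add to the product.
Fallback (from 16, back at 19): Michael addition of 16 to N-methoxy-N-methylprop-2-enamide (catalytic KOt-Bu) gives Weinreb amide F11; excess CH2=CHMgBr with inverse acidic quench converts the amide into vinyl ketone 19.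

**Step 13.** Reduction of the hydrazone at the neopentyl centre may stall, or the silyl enol ether may be lost early, exposing the C4 ketone to the reductant.
Fallback (from 24, back at 27): NaBH4 reduces the aldehyde to neopentyl alcohol F12; NaH, CS2 and MeI give xanthate F13; Bu3SnH with AIBN in toluene at 110 °C (Barton–McCombie deoxygenation) gives 27.

## Further compounds

F1 | step 11 | dimethyl 2-[(3E,5S)-3-(hydroxymethyl)-7-methyl-5-(2,4,6-trimethoxyphenyl)oct-3-en-1-yl]-2-[(2Z)-3-(trifluoromethylsulfonyloxy)penta-2,4-dien-1-yl]propanedioate | CC(C)C[C@H](c1c(OC)cc(OC)cc1OC)/C=C(CO)\CCC(C/C=C(OS(=O)(=O)C(F)(F)F)/C=C)(C(=O)OC)C(=O)OC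
F2 | step 11 | dimethyl 2-[(3E,5S)-3-(hydroxymethyl)-7-methyl-5-(2,4,6-trimethoxyphenyl)oct-3-en-1-yl]-2-[(2E)-3-(4,4,5,5-tetramethyl-1,3,2-dioxaborolan-2-yl)penta-2,4-dien-1-yl]propanedioate | CC(C)C[C@H](c1c(OC)cc(OC)cc1OC)/C=C(CO)\CCC(C/C=C(B2OC(C)(C)C(C)(C)O2)/C=C)(C(=O)OC)C(=O)OC
F3 | step 11 | dimethyl 2-[(3E,5S)-3-formyl-7-methyl-5-(2,4,6-trimethoxyphenyl)oct-3-en-1-yl]-2-[(2E)-3-(4,4,5,5-tetramethyl-1,3,2-dioxaborolan-2-yl)penta-2,4-dien-1-yl]propanedioate | CC(C)C[C@H](c1c(OC)cc(OC)cc1OC)/C=C(C=O)\CCC(C/C=C(B2OC(C)(C)C(C)(C)O2)/C=C)(C(=O)OC)C(=O)OC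
F4 | step 11 | dimethyl (4aS,5S,8aR)-4a-formyl-5-[(1S)-3-methyl-1-(2,4,6-trimethoxyphenyl)butyl]-8-(4,4,5,5-tetramethyl-1,3,2-dioxaborolan-2-yl)-3,4,4a,5,6,8a-hexahydronaphthalene-2,2(1H)-dicarboxylate | CC(C)C[C@H](c3c(OC)cc(OC)cc3OC)[C@@H]1CC=C(B4OC(C)(C)C(C)(C)O4)[C@H]2CC(C(=O)OC)(C(=O)OC)CC[C@]12C=O
F5 | step 11 | (E)-N-tosylhydrazone of F4 | CC(C)C[C@H](c3c(OC)cc(OC)cc3OC)[C@@H]1CC=C(B4OC(C)(C)C(C)(C)O4)[C@H]2CC(C(=O)OC)(C(=O)OC)CC[C@]12/C=N/NS(=O)(=O)c5ccc(C)cc5
F6 | step 11 | dimethyl (4aR,5S,8aR)-4a-methyl-5-[(1S)-3-methyl-1-(2,4,6-trimethoxyphenyl)butyl]-8-(4,4,5,5-tetramethyl-1,3,2-dioxaborolan-2-yl)-3,4,4a,5,6,8a-hexahydronaphthalene-2,2(1H)-dicarboxylate | CC(C)C[C@H](c3c(OC)cc(OC)cc3OC)[C@@H]1CC=C(B4OC(C)(C)C(C)(C)O4)[C@H]2CC(C(=O)OC)(C(=O)OC)CC[C@]12C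
F7 | step 6 | (3E)-3-[(2S)-4-methyl-2-(2,4,6-trimethoxyphenyl)pentylidene]oxolan-2-one | CC(C)C[C@H](c1c(OC)cc(OC)cc1OC)/C=C2\CCOC2=O
F8 | step 6 | ethyl (2E,4S)-2-(2-bromoethyl)-6-methyl-4-(2,4,6-trimethoxyphenyl)hept-2-enoate | CC(C)C[C@H](c1c(OC)cc(OC)cc1OC)/C=C(C(=O)OCC)\CCBr
F9 | step 7 | 2-[(3E,5S)-3-(ethoxycarbonyl)-7-methyl-5-(2,4,6-trimethoxyphenyl)oct-3-en-1-yl]propanedioic acid | CC(C)C[C@H](c1c(OC)cc(OC)cc1OC)/C=C(C(=O)OCC)\CCC(C(=O)O)C(=O)O
F10 | step 7 | 2-[(3E,5S)-3-(hydroxymethyl)-7-methyl-5-(2,4,6-trimethoxyphenyl)oct-3-en-1-yl]propanedioic acid | CC(C)C[C@H](c1c(OC)cc(OC)cc1OC)/C=C(CO)\CCC(C(=O)O)C(=O)O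
F11 | step 8 | dimethyl 2-[(3E,5S)-3-(hydroxymethyl)-7-methyl-5-(2,4,6-trimethoxyphenyl)oct-3-en-1-yl]-2-{3-[methoxy(methyl)amino]-3-oxopropyl}propanedioate | CC(C)C[C@H](c1c(OC)cc(OC)cc1OC)/C=C(CO)\CCC(CCC(=O)N(C)OC)(C(=O)OC)C(=O)OC
F12 | step 13 | dimethyl (4aS,5S,8aS)-4a-(hydroxymethyl)-5-[(1S)-3-methyl-1-(2,4,6-trimethoxyphenyl)butyl]-8-(triisopropylsilyloxy)-3,4,4a,5,6,8a-hexahydronaphthalene-2,2(1H)-dicarboxylate | CC(C)C[C@H](c3c(OC)cc(OC)cc3OC)[C@@H]1CC=C(O[Si](C(C)C)(C(C)C)C(C)C)[C@H]2CC(C(=O)OC)(C(=O)OC)CC[C@]12CO
F13 | step 13 | O-alkyl S-methyl carbonodithioate (xanthate) of F12 | CC(C)C[C@H](c3c(OC)cc(OC)cc3OC)[C@@H]1CC=C(O[Si](C(C)C)(C(C)C)C(C)C)[C@H]2CC(C(=O)OC)(C(=O)OC)CC[C@]12COC(=S)SC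
A1 | alternative 1 | dimethyl 2,4,6-trihydroxyisophthalate carrying the bis(triethylsilyl)-protected terpenyl side chain | CC(C)C[C@H](c3c(O)c(C(=O)OC)c(O)c(C(=O)OC)c3O)[C@@H]1CC[C@@](C)(O[Si](CC)(CC)CC)[C@H]2C[C@@H](C(C)(C)O[Si](CC)(CC)CC)CC[C@]12C
A2 | alternative 1 | C1′-substituted propanedioyl dichloride | CC(C)C[C@H](C(C(=O)Cl)C(=O)Cl)[C@@H]1CC[C@@](C)(O[Si](CC)(CC)CC)[C@H]2C[C@@H](C(C)(C)O[Si](CC)(CC)CC)CC[C@]12C
A3 | alternative 1 | dimethyl 3-oxopentanedioate | COC(=O)CC(=O)CC(=O)OC
A4 | alternative 2 | trans-fused decal-8-ene-4,7-dione carrying the C1 side chain | CC(C)C[C@H](c3c(OC)cc(OC)cc3OC)[C@@H]1CCC(=O)[C@H]2CC(=O)C=C[C@]12C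
A5 | alternative 2 | aldehyde tethered to a 4-methylcyclohexa-2,5-dienone | CC(C)C[C@H](c3c(OC)cc(OC)cc3OC)[C@@H](C1(C)C=CC(=O)C=C1)CCC=O
A6 | alternative 3 | trans-decal-4-one with C11 triethylsilyl ether | CC(C)C[C@H](c3c(OC)cc(OC)cc3OC)[C@@H]1CCC(=O)[C@H]2C[C@@H](C(C)(C)O[Si](CC)(CC)CC)CC[C@]12C
A7 | alternative 3 | 3-substituted cyclohex-2-enone carrying the iodide tether | CC(C)C[C@H](c3c(OC)cc(OC)cc3OC)[C@@H]1CCC(=O)C=C1CC[C@@H](CI)C(C)(C)O[Si](CC)(CC)CC
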